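**Assumption:** 5-(4-hydroxyphenyl)pentanoic acid (1) and meso-2,4-dimethylglutaric anhydride (6) are taken as commercial. Ring atoms are numbered C1 (ketone), C2 (C–N), C3, C4 (carbinol), C5, C6 (C–Cl) and side-chain atoms C1′–C9′, independent of the locants in systematic names.

## Analysis of the target

The target is a para-quinol: a cross-conjugated cyclohexa-2,5-dienone with the ketone at C1, the amide nitrogen on C2, chlorine on C6, and OH plus a 4-carboxybutyl chain on the tertiary carbinol C4. C4 is the only ring stereocentre, it is (R), and it is stereogenic solely because C2 bears nitrogen while C6 bears chlorine. With the same atom on C2 and C6 the ring has a mirror plane through C1, C4, the hydroxyl oxygen and the chain, and the two enone arms C2=C3 and C6=C5 become enantiotopic. This hidden mirror plane is the feature the route is built on: the C6–Cl bond is read as the surviving twin of a second C–Cl bond at C2, so that making the C2–N bond on a symmetric 2,6-dichloro ring sets C4 without touching it. The N-acyl group is (2E,4S,6R)-4,6,8-trimethylnona-2,7-dienoyl, a syn-1,3-dimethyl pair (C4′, C6′) between a conjugated E-enamide and an isopropylidene alkene. Ring C4 and C4′ are seven bonds apart, so neither stereochemical domain can control the other and C4 needs an external source of chirality. Sensitive groups are the chlorodienone (Michael acceptor, labile to base and nucleophiles), the doubly allylic tertiary alcohol (ionisation and dienone–phenol rearrangement in acid), the enamide, the acid-labile trisubstituted alkene and the epimerisable α-methyl aldehydes on the way to the side chain. The difficulty is therefore not the ring, which phenol oxidation delivers at once, but single-enantiomer control of a quaternary carbinol whose two ring neighbours differ only one atom further out.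

## Retrosynthetic reasoning

**15 ⇒ 14.** The carboxylic acid is carried as the methyl ester 14. The ester goes on in the first step, keeps a carboxylate out of the base-mediated coupling, and is removed last by an enzyme at neutral pH, because the chlorodienone tolerates neither hydroxide nor strong acid.

**14 ⇒ 5 + 13 (key disconnection).** The C2–N bond is cut. Putting chlorine back on C2 gives 5, in which C2 and C6 are identical; 5 has a mirror plane, is achiral and can be made with no stereocontrol at all. The cut is made here and not at C4–O or C4–C because it is the only ring bond whose formation can distinguish the two enone arms while delivering the whole side chain. The forward reaction has to replace one of two enantiotopic chlorines by the nitrogen of the primary amide 13 under control of a chiral palladium catalyst, and stop after one coupling. The gain is threefold: the two halves meet in the step that defines C4, the chlorine of the target needs no separate introduction, and both partners are simple.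

**5 ⇒ 4 ⇒ 2 ⇒ 1.** The C4–O bond is made by hydroxylative dearomatisation of the symmetric dichlorophenol 4, at a stage where the two faces of the arene are equivalent and no selectivity is asked for. The two chlorines come from double ortho-chlorination of 2, whose para position is blocked, and 2 is the methyl ester of 1.

**13 ⇒ 11.** The C2′=C3′ bond is cut to a Wittig olefination of aldehyde 12 with an amide-stabilised ylide. This installs the E-alkene and the primary amide together and under neutral conditions, so the α-stereocentre C4′ is not put at risk; 12 is made and used in the same flask from alcohol 11.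

**11 ⇒ 9.** The C7′=C8′ bond is cut to a Wittig olefination of aldehyde 9 with a non-stabilised isopropylidene ylide. Two identical methyl groups on the new alkene mean no geometry has to be controlled; the acetate 10 formed first is cleaved in the same flask.

**9 ⇒ 8 ⇒ 7 ⇒ 6.** Both methyl stereocentres are taken intact from the meso anhydride 6 through the meso diol 7. The only stereochemical decision is which end of the meso chain becomes which alkene, and a lipase makes it in one acetylation to 8. Cutting the side chain at the two alkenes and not between C4′ and C6′ avoids building the syn-1,3-dimethyl relationship altogether.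

## Alternatives that were turned down

**Alternative 1:** the textbook disconnection of the C4–OH bond. The forward key step is oxidation of the fully assembled amidophenol A1 with PhI(OAc)2 in aqueous MeCN, so that water adds para to the phenol oxygen and gives 14 directly. It was turned down because the two faces of A1 differ only in Cl against NHCOR at the positions ortho to the phenol oxygen, and the side-chain stereocentres are seven bonds from C4, so no substrate bias exists and an unselective mixture at C4 is expected. A chiral aryl iodide would have to steer an unbound water molecule at the para carbon, far from the oxygen through which the phenol binds to trivalent iodine. A1 also costs a linear nitration, chlorination, reduction and acylation sequence and commits the complete side chain before the unselective step. It is kept only as the fallback.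

**Alternative 2:** disconnection of the C4–C bond to the chain (quinone monoketal logic). The forward key step is 1,2-addition of the ester-bearing organozinc reagent A3, or a more reactive metal derivative of it, to the ketone of the amido chloro quinone monoketal A2, followed by acid hydrolysis of the ketal to unveil C1=O. It was turned down because the two faces of that ketone differ only through N against Cl on the β-carbons, which no chiral promoter of organometallic addition can be expected to read. An ester-tolerant organometallic is also poorly matched to 1,2-addition on a hindered dienone (conjugate addition and N–H deprotonation compete), and A2 itself needs four to five steps. The result would again be both C4 configurations after a longer route.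

**Alternative 3:** disconnection of the C6–Cl bond and the C5=C6 alkene to an oxirane. The forward key step treats the syn-epoxyquinol A4 with HCl: chloride opens the oxirane at C6, α to the ketone, and the resulting β-hydroxy ketone loses water to the chlorodienone. It was turned down because it moves the stereochemical problem to A4, which has three contiguous stereocentres of which two are destroyed again, and whose synthesis needs an enantioselective epoxidation of a quinone monoketal plus the unselective carbinol construction of Alternative 2, at least six more steps. The HCl step further endangers the tertiary allylic alcohol and the isopropylidene alkene.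

Key step: step 9

## Route

Step 1
Reactants: 1 5-(4-hydroxyphenyl)pentanoic acid
Product: 2 methyl 5-(4-hydroxyphenyl)pentanoate
Conditions: MeOH, H2SO4 (cat.), reflux
Reagents that add atoms: methanol, CO
Why: Fischer esterification; the phenol is not alkylated under acid catalysis, and the ester keeps a carboxylate out of the base-mediated coupling of step 9.

Step 2
Reactants: 2 methyl 5-(4-hydroxyphenyl)pentanoate
Product: 4 methyl 5-(3,5-dichloro-4-hydroxyphenyl)pentanoate, via monochlorophenol 3 (not isolated)
Conditions: SO2Cl2 (2.1 equiv), i-Bu2NH (5 mol %), toluene, 65 °C
Reagents that add atoms: sulfuryl chloride, O=S(=O)(Cl)Cl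
Why: Amine-catalysed electrophilic chlorination of phenols with SO2Cl2 is ortho-selective; the para position is blocked and the two ortho positions are equivalent, so two equivalents should give the symmetric 2,6-dichlorophenol through 3.

Step 3
Reactants: 4 methyl 5-(3,5-dichloro-4-hydroxyphenyl)pentanoate
Product: 5 methyl 5-(3,5-dichloro-1-hydroxy-4-oxocyclohexa-2,5-dien-1-yl)pentanoate
Conditions: PhI(OCOCF3)2 (1.2 equiv), MeCN/H2O 3:1, 0 °C
Reagents that add atoms: water, O
Why: Hydroxylative oxidative dearomatisation with a trivalent iodine reagent: ligand exchange at iodine and loss of iodobenzene make the para carbon electrophilic and water adds there. The product keeps the mirror plane through C1 and C4, so no stereochemical question arises, and the remote ester cannot compete as an internal nucleophile.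

Step 4
Reactants: 6 meso-2,4-dimethylglutaric anhydride, (3R,5S)-3,5-dimethyloxane-2,6-dione
Product: 7 meso-(2R,4S)-2,4-dimethylpentane-1,5-diol
Conditions: LiAlH4, THF, 0 °C to reflux; aqueous NaOH work-up
Reagents that add atoms: none
Why: Hydride reduction of a cyclic anhydride to the diol; the cis relationship of the two methyl groups is carried over unchanged and the product is meso.

Step 5
Reactants: 7 meso-(2R,4S)-2,4-dimethylpentane-1,5-diol
Product: 8 (2S,4R)-5-hydroxy-2,4-dimethylpentyl acetate
Conditions: Pseudomonas fluorescens lipase, vinyl acetate, THF, 25 °C
Reagents that add atoms: vinyl acetate, C=COC(C)=O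
Why: Enzymatic desymmetrisation by irreversible transesterification; the lipase is expected to acetylate the hydroxymethyl arm on the (S)-configured carbon and leave the arm on the (R)-configured carbon free. This one operation fixes both side-chain stereocentres, and the reaction is stopped when 7 is consumed to limit diacetate formation.

Step 6
Reactants: 8 (2S,4R)-5-hydroxy-2,4-dimethylpentyl acetate
Product: 9 (2S,4R)-2,4-dimethyl-5-oxopentyl acetate
Conditions: Dess–Martin periodinane (1.2 equiv), CH2Cl2, 0 °C to rt; crude product used at once
Reagents that add atoms: none
Why: Dess–Martin oxidation of a primary alcohol under neutral conditions that should not epimerise the α-methyl stereocentre; the aldehyde is configurationally labile and is therefore not stored.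

Step 7
Reactants: 9 (2S,4R)-2,4-dimethyl-5-oxopentyl acetate
Product: 11 (2S,4R)-2,4,6-trimethylhept-5-en-1-ol, via acetate 10 (not isolated)
Conditions: i-PrPPh3I (1.4 equiv), n-BuLi (1.35 equiv), THF, 0 °C; then 9, −78 to 0 °C; then MeOH, K2CO3 (cat.), rt
Reagents that add atoms: isopropyltriphenylphosphonium iodide, CC(C)[P+](c1ccccc1)(c1ccccc1)c1ccccc1.[I-]
Why: Wittig olefination with the non-stabilised isopropylidene ylide at low temperature builds the C7′=C8′ alkene, with no E/Z question because the new carbon carries two methyl groups. Methanol and catalytic base added to the same flask transesterify acetate 10 to alcohol 11.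

Step 8
Reactants: 11 (2S,4R)-2,4,6-trimethylhept-5-en-1-ol
Product: 13 (2E,4S,6R)-4,6,8-trimethylnona-2,7-dienamide, via aldehyde 12 (not isolated)
Conditions: TEMPO (10 mol %), PhI(OAc)2 (1.05 equiv), CH2Cl2, rt; then Ph3P=CHCONH2 (2 equiv), rt to 40 °C
Reagents that add atoms: 2-(triphenyl-λ5-phosphanylidene)acetamide, NC(=O)C=P(c1ccccc1)(c1ccccc1)c1ccccc1
Why: One-pot oxoammonium oxidation and Wittig olefination with a stabilised ylide; the α-chiral aldehyde 12 is formed and consumed under neutral conditions, which protects C4′. Stabilised ylides give the E-alkene, and the primary amide needed for step 9 is installed directly.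

Step 9
Reactants: 5 methyl 5-(3,5-dichloro-1-hydroxy-4-oxocyclohexa-2,5-dien-1-yl)pentanoate (1.5 equiv); 13 (2E,4S,6R)-4,6,8-trimethylnona-2,7-dienamide (1.0 equiv)
Product: 14 methyl 5-[(1R)-3-chloro-1-hydroxy-4-oxo-5-[[(2E,4S,6R)-4,6,8-trimethylnona-2,7-dienoyl]amino]cyclohexa-2,5-dien-1-yl]pentanoate
Conditions: Pd2(dba)3 (2.5 mol %), DTBM-SEGPHOS (6 mol %, whichever enantiomer gives (R) at ring C4), K3PO4 (1.5 equiv), toluene, 60 °C
Reagents that add atoms: none
Why: Proposed new method: ligated zerovalent palladium should add oxidatively to one of the two enantiotopic α-chloroenone C–Cl bonds of 5, phosphate-assisted exchange of chloride on divalent palladium for the deprotonated amide 13 follows, and C–N reductive elimination, which is easy from an electron-poor alkenyl ligand, releases 14; the closest known reaction types are the palladium-catalysed amidation of alkenyl halides and α-halo enones (Buchwald–Hartwig type) and the enantioselective desymmetrising N-arylation of prochiral dihalides with axially chiral bisphosphines, neither yet shown for a prochiral 2,6-dichlorodienone. No ring is closed; the step joins the complete side chain to the ring through the C2–N bond. The one new stereocentre, ring C4, is created without any bond being made to it: its configuration depends only on which of the two chlorines is replaced, and that choice is under control of the chiral ligand. The metal is expected to approach the dienone on the hydroxyl face, the less hindered face of a 4-alkyl-4-hydroxycyclohexadienone, and on that face the two chloroalkene arms are mirror images, so a ligand that reads the prochiral face of a chloroenone tells the two chlorines apart. Mono-coupling is secured by the excess of 5 and by the fact that a second amidation would consume mainly the minor C4 epimer, whose remaining chlorine is the one the catalyst prefers. N- over O-coupling is secured by the much stronger binding of an amidate than of a hindered tertiary alkoxide to palladium, and the weak insoluble base leaves the methyl ester and the dienone alone. Because 13 is a single enantiomer, a wrong choice of chlorine gives a diastereomer of 14 and not its enantiomer, so the selectivity can be read directly, the minor isomer can be removed by chromatography, and the ligand antipode is chosen accordingly.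

Step 10
Reactants: 14 methyl 5-[(1R)-3-chloro-1-hydroxy-4-oxo-5-[[(2E,4S,6R)-4,6,8-trimethylnona-2,7-dienoyl]amino]cyclohexa-2,5-dien-1-yl]pentanoate
Product: 15 5-[(1R)-3-chloro-1-hydroxy-4-oxo-5-[[(2E,4S,6R)-4,6,8-trimethylnona-2,7-dienoyl]amino]cyclohexa-2,5-dien-1-yl]pentanoic acid (target)
Conditions: immobilised Candida antarctica lipase B, phosphate buffer pH 7.0/acetone 4:1, 30 °C
Reagents that add atoms: water, O
Why: Lipase-catalysed hydrolysis of an unhindered straight-chain methyl ester at neutral pH, the standard answer for base- and acid-labile hydroxy enones; the enamide, the chlorodienone, the tertiary alcohol and all three stereocentres should be untouched.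

## Compound list

1 | 5-(4-hydroxyphenyl)pentanoic acid | OC(=O)CCCCc1ccc(O)cc1 | starting material
2 | methyl 5-(4-hydroxyphenyl)pentanoate | COC(=O)CCCCc1ccc(O)cc1 | intermediate
3 | methyl 5-(3-chloro-4-hydroxyphenyl)pentanoate | COC(=O)CCCCc1ccc(O)c(Cl)c1 | intermediate (not isolated)
4 | methyl 5-(3,5-dichloro-4-hydroxyphenyl)pentanoate | COC(=O)CCCCc1cc(Cl)c(O)c(Cl)c1 | intermediate
5 | methyl 5-(3,5-dichloro-1-hydroxy-4-oxocyclohexa-2,5-dien-1-yl)pentanoate (achiral) | COC(=O)CCCCC1(O)C=C(Cl)C(=O)C(Cl)=C1 | intermediate
6 | meso-2,4-dimethylglutaric anhydride, (3R,5S)-3,5-dimethyloxane-2,6-dione | O=C1[C@H](C)C[C@H](C)C(=O)O1 | starting material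
7 | meso-(2R,4S)-2,4-dimethylpentane-1,5-diol | OC[C@H](C)C[C@H](C)CO | intermediate
8 | (2S,4R)-5-hydroxy-2,4-dimethylpentyl acetate | OC[C@H](C)C[C@H](C)COC(C)=O | intermediate
9 | (2S,4R)-2,4-dimethyl-5-oxopentyl acetate | O=C[C@H](C)C[C@H](C)COC(C)=O | intermediate
10 | (2S,4R)-2,4,6-trimethylhept-5-en-1-yl acetate | CC(C)=C[C@H](C)C[C@H](C)COC(C)=O | intermediate (not isolated)
11 | (2S,4R)-2,4,6-trimethylhept-5-en-1-ol | CC(C)=C[C@H](C)C[C@H](C)CO | intermediate
12 | (2S,4R)-2,4,6-trimethylhept-5-enal | CC(C)=C[C@H](C)C[C@H](C)C=O | intermediate (not isolated)
13 | (2E,4S,6R)-4,6,8-trimethylnona-2,7-dienamide | CC(C)=C[C@H](C)C[C@H](C)/C=C/C(N)=O | intermediate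
14 | methyl 5-[(1R)-3-chloro-1-hydroxy-4-oxo-5-[[(2E,4S,6R)-4,6,8-trimethylnona-2,7-dienoyl]amino]cyclohexa-2,5-dien-1-yl]pentanoate | CC(C)=C[C@H](C)C[C@H](C)/C=C/C(=O)NC1=C[C@](O)(CCCCC(=O)OC)C=C(Cl)C1=O | intermediate
15 | 5-[(1R)-3-chloro-1-hydroxy-4-oxo-5-[[(2E,4S,6R)-4,6,8-trimethylnona-2,7-dienoyl]amino]cyclohexa-2,5-dien-1-yl]pentanoic acid | CC(C)=C[C@H](C)C[C@H](C)/C=C/C(=O)NC1=C[C@](O)(CCCCC(=O)O)C=C(Cl)C1=O | target

## Step count and least certain steps

Total step count: 10 (steps 1–3 for the ring partner, steps 4–8 for the amide, steps 9 and 10 after the union). Longest linear sequence: 7 steps (6 → 7 → 8 → 9 → 11 → 13 → 14 → 15).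

**Step 9 (key step, proposed new method).** The most likely failure is poor discrimination between the two enantiotopic C–Cl bonds, because the ligand must sense the difference between OH and the chain at C4 two atoms from the reacting carbon, and any approach from the chain face works against the selection. The second risk is slow oxidative addition into the C–Cl bond, which would give the base time to promote conjugate addition of the amide or the tertiary alkoxide to the dienone. The fallback uses known chemistry, gives up the desymmetrisation and forms the C2–N bond by acylation before the ring is dearomatised; it sets out from 2 and 11 and comes back at 14. Nitration of 2 (HNO3, AcOH) would give methyl 5-(4-hydroxy-3-nitrophenyl)pentanoate F1, chlorination of the remaining ortho position (N-chlorosuccinimide, MeCN) methyl 5-(3-chloro-4-hydroxy-5-nitrophenyl)pentanoate F2, and reduction with Fe and NH4Cl in aqueous ethanol methyl 5-(3-amino-5-chloro-4-hydroxyphenyl)pentanoate F3. In parallel 11 is oxidised as in step 8 and aldehyde 12 is trapped with Ph3P=CHCO2Et to give ethyl (2E,4S,6R)-4,6,8-trimethylnona-2,7-dienoate F4, which LiOH hydrolyses to (2E,4S,6R)-4,6,8-trimethylnona-2,7-dienoic acid F5. Carbodiimide coupling of F3 with F5 gives methyl 5-[3-chloro-4-hydroxy-5-[[(2E,4S,6R)-4,6,8-trimethylnona-2,7-dienoyl]amino]phenyl]pentanoate F6, the same compound as A1. Oxidation of F6 with PhI(OAc)2 in aqueous MeCN should give 14 together with its C4 epimer methyl 5-[(1S)-3-chloro-1-hydroxy-4-oxo-5-[[(2E,4S,6R)-4,6,8-trimethylnona-2,7-dienoyl]amino]cyclohexa-2,5-dien-1-yl]pentanoate F7; the two are diastereomers and are separated by preparative HPLC.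

**Step 10.** The most likely failure is deactivation of the enzyme through covalent capture of its nucleophilic residues by the chlorodienone, together with slow turnover of a large lipophilic ester. The fallback removes the protecting group from the plan; it sets out from 1 and comes back at 15. Chlorination of 1 under the conditions of step 2 would give 5-(3,5-dichloro-4-hydroxyphenyl)pentanoic acid F8, dearomatisation as in step 3 gives 5-(3,5-dichloro-1-hydroxy-4-oxocyclohexa-2,5-dien-1-yl)pentanoic acid F9, and the coupling of step 9 run on F9 with 13 and one further equivalent of K3PO4 in tert-amyl alcohol delivers 15 directly as its carboxylate.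

**Step 3.** The most likely failure is sluggish oxidation of the electron-poor dichlorophenol, with capture of the activated arene by trifluoroacetate or over-oxidation taking over. The fallback changes the oxygen source from water to singlet oxygen; it sets out from 4 and comes back at 5. Oxone and NaHCO3 in aqueous MeCN generate singlet oxygen, which adds to the para carbon of the phenolate to give methyl 5-(3,5-dichloro-1-hydroperoxy-4-oxocyclohexa-2,5-dien-1-yl)pentanoate F10, and dimethyl sulfide reduces the hydroperoxide to 5.

**Step 5.** The most likely failure is incomplete selection between the two enantiotopic hydroxymethyl groups, or over-acetylation, either of which lowers the enantiomeric purity of the whole side chain; a reversed sense of the enzyme would have the same effect. The fallback desymmetrises the anhydride chemically; it sets out from 6 and comes back at 11. Alkaloid-mediated methanolysis of 6 (quinidine or quinine, whichever pseudoenantiomer delivers methanol to the carbonyl on the (S)-configured carbon, toluene, −55 °C) gives (2R,4S)-5-methoxy-2,4-dimethyl-5-oxopentanoic acid F11. BH3·SMe2 reduces the acid selectively to methyl (2S,4R)-5-hydroxy-2,4-dimethylpentanoate F12, Dess–Martin oxidation gives methyl (2S,4R)-2,4-dimethyl-5-oxopentanoate F13, the Wittig reaction of step 7 gives methyl (2S,4R)-2,4,6-trimethylhept-5-enoate F14, and LiAlH4 reduces F14 to 11.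

**Step 7.** The most likely failure is epimerisation of the α-stereocentre of 9 by the strongly basic ylide before olefination, which would leak the anti-dimethyl isomer into the side chain. The fallback reverses the polarity of the olefination so that no α-chiral aldehyde is exposed to base; it sets out from 8 and comes back at 10. Appel iodination of 8 (I2, PPh3, imidazole) gives (2S,4R)-5-iodo-2,4-dimethylpentyl acetate F15, heating with PPh3 in MeCN gives [(2R,4S)-5-acetoxy-2,4-dimethylpentyl]triphenylphosphonium iodide F16, and deprotonation with NaHMDS at −78 °C followed by acetone gives 10, whose stereocentre is now β to the ylide carbon and cannot epimerise.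

## Further compounds

F1 | step 9 | methyl 5-(4-hydroxy-3-nitrophenyl)pentanoate | COC(=O)CCCCc1ccc(O)c(c1)[N+](=O)[O-]
F2 | step 9 | methyl 5-(3-chloro-4-hydroxy-5-nitrophenyl)pentanoate | COC(=O)CCCCc1cc(Cl)c(O)c(c1)[N+](=O)[O-]
F3 | step 9 | methyl 5-(3-amino-5-chloro-4-hydroxyphenyl)pentanoate | COC(=O)CCCCc1cc(N)c(O)c(Cl)c1
F4 | step 9 | ethyl (2E,4S,6R)-4,6,8-trimethylnona-2,7-dienoate | CC(C)=C[C@H](C)C[C@H](C)/C=C/C(=O)OCC
F5 | step 9 | (2E,4S,6R)-4,6,8-trimethylnona-2,7-dienoic acid | CC(C)=C[C@H](C)C[C@H](C)/C=C/C(=O)O
F6 | step 9 | methyl 5-[3-chloro-4-hydroxy-5-[[(2E,4S,6R)-4,6,8-trimethylnona-2,7-dienoyl]amino]phenyl]pentanoate | CC(C)=C[C@H](C)C[C@H](C)/C=C/C(=O)Nc1cc(CCCCC(=O)OC)cc(Cl)c1O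
F7 | step 9 | methyl 5-[(1S)-3-chloro-1-hydroxy-4-oxo-5-[[(2E,4S,6R)-4,6,8-trimethylnona-2,7-dienoyl]amino]cyclohexa-2,5-dien-1-yl]pentanoate | CC(C)=C[C@H](C)C[C@H](C)/C=C/C(=O)NC1=C[C@@](O)(CCCCC(=O)OC)C=C(Cl)C1=O
F8 | step 10 | 5-(3,5-dichloro-4-hydroxyphenyl)pentanoic acid | OC(=O)CCCCc1cc(Cl)c(O)c(Cl)c1
F9 | step 10 | 5-(3,5-dichloro-1-hydroxy-4-oxocyclohexa-2,5-dien-1-yl)pentanoic acid | OC(=O)CCCCC1(O)C=C(Cl)C(=O)C(Cl)=C1
F10 | step 3 | methyl 5-(3,5-dichloro-1-hydroperoxy-4-oxocyclohexa-2,5-dien-1-yl)pentanoate | COC(=O)CCCCC1(OO)C=C(Cl)C(=O)C(Cl)=C1
F11 | step 5 | (2R,4S)-5-methoxy-2,4-dimethyl-5-oxopentanoic acid | OC(=O)[C@H](C)C[C@H](C)C(=O)OC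
F12 | step 5 | methyl (2S,4R)-5-hydroxy-2,4-dimethylpentanoate | OC[C@H](C)C[C@H](C)C(=O)OC
F13 | step 5 | methyl (2S,4R)-2,4-dimethyl-5-oxopentanoate | O=C[C@H](C)C[C@H](C)C(=O)OC
F14 | step 5 | methyl (2S,4R)-2,4,6-trimethylhept-5-enoate | CC(C)=C[C@H](C)C[C@H](C)C(=O)OC
F15 | step 7 | (2S,4R)-5-iodo-2,4-dimethylpentyl acetate | IC[C@H](C)C[C@H](C)COC(C)=O
F16 | step 7 | [(2R,4S)-5-acetoxy-2,4-dimethylpentyl]triphenylphosphonium iodide | c1ccccc1[P+](c1ccccc1)(c1ccccc1)C[C@H](C)C[C@H](C)COC(C)=O.[I-]
A1 | alternative 1 | methyl 5-[3-chloro-4-hydroxy-5-[[(2E,4S,6R)-4,6,8-trimethylnona-2,7-dienoyl]amino]phenyl]pentanoate | CC(C)=C[C@H](C)C[C@H](C)/C=C/C(=O)Nc1cc(CCCCC(=O)OC)cc(Cl)c1O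
A2 | alternative 2 | (2E,4S,6R)-N-(5-chloro-6,6-dimethoxy-3-oxocyclohexa-1,4-dien-1-yl)-4,6,8-trimethylnona-2,7-dienamide | CC(C)=C[C@H](C)C[C@H](C)/C=C/C(=O)NC1=CC(=O)C=C(Cl)C1(OC)OC
A3 | alternative 2 | (5-methoxy-5-oxopentyl)zinc bromide | COC(=O)CCCC[Zn]Br
A4 | alternative 3 | methyl 5-[(4R,5S,6R)-5,6-epoxy-4-hydroxy-1-oxo-2-[[(2E,4S,6R)-4,6,8-trimethylnona-2,7-dienoyl]amino]cyclohex-2-en-4-yl]pentanoate (ring locants of the analysis, oxirane syn to the hydroxyl) | CC(C)=C[C@H](C)C[C@H](C)/C=C/C(=O)NC1=C[C@](O)(CCCCC(=O)OC)[C@H]2O[C@H]2C1=O
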